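Friday's flask ends with 13.7% side product against 8.5% in Wednesday's, and with 37.3% target against 19.4%, so watch how much target stands beside starting material, and for how long.

in all of them: free catalyst 21 µM
- Saturday's: starting material 10 mM; second substrate 5 mM; partner 12 mM; run made earlier
- Wednesday's: starting material 10 mM; second substrate 5 mM; partner 8 mM; run made earlier
- Friday's: starting material 10 mM; second substrate 5 mM; partner 18 mM; run made earlier
- blue: starting material 10 mM (fed, over 5.0 min); second substrate 5.00 mM; partner 12.0 mM; all else is in the flask from the start; the feed brings no volume worth counting; time 6.0 min
- amber: starting material 10 mM; second substrate 5.00 mM; partner 12.0 mM; everything together at the start; time 6.0 min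
- grey: starting material 10 mM; second substrate 5.00 mM; partner 12.0 mM (fed, over 5.0 min); all else is in the flask from the start; the feed brings no volume worth counting; time 6.0 min

- Saturday's (time / min: side product / %, target / %): 0.250: 0, 2.6; 0.417: 0, 6.8; 0.667: 0.2, 11.6; 1.00: 2.2, 13.8; 1.50: 3.4, 18.3; 2.50: 7.2, 24.3; 4.00: 10.4, 26.7
- Wednesday's (time / min: side product / %, target / %): 0.250: 0, 2.5; 0.667: 0.9, 7.6; 1.33: 0.4, 10.5; 2.00: 3.0, 15.5; 3.00: 3.1, 18.0; 4.00: 7.7, 18.3; 5.00: 8.5, 19.4
- Friday's (time / min: side product / %, target / %): 0.417: 0, 10.5; 0.667: 0.8, 16.3; 0.833: 2.6, 19.0; 1.33: 1.0, 25.7; 2.00: 6.8, 30.8; 3.00: 7.5, 34.1; 5.00: 13.7, 37.3

(readings scatter by 1 percentage point)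

- the flask that comes out highest in amount of side product, in percent of the starting material charged; "all alike" if 1.5 percentage points covers them all (blue / amber / grey / all alike)
- amount of side product at the end, in percent of the starting material charged, blue
- amount of side product at the end, in percent of the starting material charged, amber
- amount of side product at the end, in percent of the starting material charged, grey

- percent here means starting material units held: one side product counts as two
- a reading or a percentage of target counts all its forms, free or not

In the first instants target formation is the fast event: Friday's target climbs at 0.252 /min of the charge, while side product reads 0% at 0.417 min. By its last reading Saturday's catalyst has turned over into target about 152 times, counting half of the side product reading as target, yet c(free catalyst) is 21 µM against 10 mM of starting material. So the balance can ignore it: the share of starting material left is a = 1 − T − O, with T and O the target and side product readings. In the middle target bends over: Saturday's gains 6 percentage points between 1.50 min and 2.50 min, then 2.4 points up to 4.00 min.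

Late on, side product keeps climbing: Friday's slope from 3.00 min to 5.00 min is 0.0310 /min, slower than the early target rate. Dividing it by the mean T, 35.7%, and the mean a, 53.7%, gives 0.162 /min, the side-product coefficient σ, the rate of side product per unit of T times a. It is a reading, and the scatter of the two side product readings alone comes to 22.8% of its value. Amber has Saturday's charges, so I carry Saturday's last reading forward at σTa to 6.0 min, with T and a held at that reading, and commit to 15.8% as an estimate. In blue and grey the feed takes 5.0 min of the 6.0 min, so I expect both below amber.

The forecast says amber, with 7.5% for blue, 15.5% for amber and 9.5% for grey, arguing for blue that “low starting material early suppresses both target and side product”.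

The flask gives amber, with 4.84% for blue, 14.1% for amber and 8.23% for grey.

    starting material + free catalyst ⇌ catalyst intermediate A (K = 43.0 /M, k = 3970 /M/s)
    partner + catalyst intermediate A → free catalyst + target (k = 620 /M/s)
    second substrate + free catalyst ⇌ catalyst intermediate B (K = 87.0 /M, k = 1060 /M/s)
    partner + catalyst intermediate B → free catalyst + second product (k = 203 /M/s)
    free catalyst + target ⇌ idle complex, settled at all times (K = 34.0 /M)
    partner → decomposed reagent (k = 0.00560 /s)
    starting material + target → side product (k = 0.134 /M/s)

Amber lies below my 15.8%, and blue lies near the forecast's low end, 4%. In grey's last 1.00 min, σTa gives 2.5 points, and grey gains 2.5 points. Now take blue with c(partner) at 48 mM. It ends with 44.6% target and 46% starting material, so σTa there is 0.0331 /min, against 0.0175 /min in blue. That neighbouring flask holds 9.51% side product.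

(The earlier runs and the new flask are calculated with made-up constants.)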